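## Retrosynthetic overview

- The target is the (3R,4R)-trans-3,4-dibenzylbutyrolactone. Three late simplifications are used: the phenol is carried as a benzyl ether, the ring OCH2 carbon C5 as a menthyl acetal (a temporary stereocentre), and the benzylic CH2 of the 3,4-dimethoxybenzyl group as a 1,3-dithiane carbon.
- Key disconnection: the bond between that benzylic carbon and lactone C4. It is made by 1,4-addition of the polarity-reversed aldehyde carbon of veratraldehyde (as its 2-lithio-1,3-dithiane) to (5R)-5-(l-menthyloxy)furan-2(5H)-one. The C3 enolate left behind is benzylated in the same flask by 4-(benzyloxy)-3,5-dimethoxybenzyl bromide, so both C–C bonds and both stereocentres arise in one operation.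
- Enabling feature: C4 lies β to the lactone carbonyl C2, so the C3=C4 bond of a butenolide accepts a nucleophile at C4 and leaves an enolate at C3. The carbon to be attached is benzylic to the dimethoxyphenyl ring, so it can sit at the aldehyde oxidation level as an aryl- and sulfur-stabilised carbanion. C5, next to C4, can hold an acetal stereocentre that shields one ring face.
- Ring order: the five-membered oxygen ring is made first (furfural to the hydroxybutenolide, then the menthyl acetal) and survives the key step. It is opened and reclosed once when C5 is taken from acetal to CH2. Both benzene rings are bought; the dithiane ring is temporary.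

Key step: step 7

Remark: the SMILES is read as the (3R,4R)-trans-lactone; compound 3 is a racemic, configurationally labile hemiacetal and is drawn without a descriptor.

## Route

Step 1
Reactants: 1 furfural (furan-2-carbaldehyde)
Product: 3 5-hydroxyfuran-2(5H)-one (racemic hemiacetal), via furfural endoperoxide 2 (not isolated)
Conditions: O2, methylene blue (cat.), hν (visible), MeOH, rt
Reagents that add atoms: dioxygen, O=O
Why: Singlet-oxygen [4+2] photooxygenation of the furan diene gives endoperoxide 2, whose methanolysis at the formyl group fragments the C–CHO and O–O bonds to the hydroxybutenolide and methyl formate.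

Step 2
Reactants: 3 5-hydroxyfuran-2(5H)-one; 4 (−)-menthol [(1R,2S,5R)-2-isopropyl-5-methylcyclohexan-1-ol]
Product: 5 (5R)-5-(l-menthyloxy)furan-2(5H)-one
Conditions: cat. p-TsOH, PhMe, reflux (Dean–Stark); crystallisation from petroleum ether, mother liquor re-equilibrated with cat. p-TsOH and recrystallised
Reagents that add atoms: none
Why: Acid-catalysed acetalisation through the acyloxy-stabilised oxocarbenium ion gives both C5 epimers, and the 5R centre is set by crystallisation-induced diastereomer transformation, the less soluble (5R)-menthyl acetal crystallising while the acetal centre epimerises under acid in solution.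

Step 3
Reactants: 6 veratraldehyde (3,4-dimethoxybenzaldehyde)
Product: 7 2-(3,4-dimethoxyphenyl)-1,3-dithiane
Conditions: HS(CH2)3SH, BF3·OEt2 (cat.), CH2Cl2, 0 °C → rt
Reagents that add atoms: propane-1,3-dithiol, SCCCS
Why: Lewis-acid-catalysed dithioacetalisation of an aryl aldehyde masks the carbonyl carbon as an acidic C–H for later polarity reversal.

Step 4
Reactants: 8 syringaldehyde (4-hydroxy-3,5-dimethoxybenzaldehyde)
Product: 9 4-(benzyloxy)-3,5-dimethoxybenzaldehyde
Conditions: BnBr, K2CO3, DMF, 60 °C
Reagents that add atoms: benzyl bromide, BrCc1ccccc1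
Why: Williamson etherification of the phenoxide; the benzyl ether prevents quinone-methide formation from the later benzylic bromide and tolerates the organolithium, borohydride and hydroxide steps.

Step 5
Reactants: 9 4-(benzyloxy)-3,5-dimethoxybenzaldehyde
Product: 10 [4-(benzyloxy)-3,5-dimethoxyphenyl]methanol
Conditions: NaBH4, MeOH/THF, 0 °C
Reagents that add atoms: none
Why: Borohydride reduction of an aryl aldehyde to the benzylic alcohol.

Step 6
Reactants: 10 [4-(benzyloxy)-3,5-dimethoxyphenyl]methanol
Product: 11 4-(benzyloxy)-3,5-dimethoxybenzyl bromide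
Conditions: PBr3, Et2O, 0 °C
Reagents that add atoms: phosphorus tribromide, BrP(Br)Br
Why: SN2 bromination of the benzylic alcohol through its phosphite ester; the 4-alkoxy group flanked by two methoxy groups should leave the bromide isolable, as for 3,4,5-trimethoxybenzyl bromide.

Step 7
Reactants: 7 2-(3,4-dimethoxyphenyl)-1,3-dithiane; 5 (5R)-5-(l-menthyloxy)furan-2(5H)-one; 11 4-(benzyloxy)-3,5-dimethoxybenzyl bromide
Product: 14 (3R,4R,5R)-3-[4-(benzyloxy)-3,5-dimethoxybenzyl]-4-[2-(3,4-dimethoxyphenyl)-1,3-dithian-2-yl]-5-(l-menthyloxy)dihydrofuran-2(3H)-one, via lithiated dithiane 12 (not isolated), via lithium enolate 13 (not isolated)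
Conditions: n-BuLi, THF, −78 → −20 °C; then 5, THF, −78 °C; then 11, DMPU, −78 °C → rt; aq. NH4Cl
Reagents that add atoms: n-butyllithium, [Li]CCCC (supplies only the lithium of 12 and 13; none of its atoms stays in 14)
Why: Deprotonation of 7 gives the sulfur- and aryl-stabilised carbanion 12, an acyl-anion equivalent in which the veratraldehyde carbon has reversed polarity; it adds in a 1,4 sense to C4 of butenolide 5 and leaves lithium enolate 13, which is C-benzylated at C3 by bromide 11 in an SN2 step. The closest known reaction type is the tandem conjugate addition–enolate alkylation of lithiated aryl dithioacetals with 5-alkoxyfuran-2(5H)-ones, a three-component Michael-initiated coupling. No ring is closed: the lactone and dithiane rings are present beforehand and the step makes two exocyclic C–C bonds on the lactone ring. The C4 stereocentre is controlled by the C5 acetal centre, because the menthyloxy group shields its own face and the anion enters anti to it; the C3 stereocentre is controlled by C4, because the bromide approaches the planar enolate anti to the very large dithianyl substituent, which should give the 3,4-trans-4,5-trans lactone. The step needs 1,4- over 1,2-addition and C-alkylation without proton exchange: the soft, hindered, delocalised dithiane anion and the unhindered β-carbon of the ring-locked enoate secure the first, and the reactive benzylic bromide with DMPU as donor cosolvent secures the second.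

Step 8
Reactants: 14 (3R,4R,5R)-3-[4-(benzyloxy)-3,5-dimethoxybenzyl]-4-[2-(3,4-dimethoxyphenyl)-1,3-dithian-2-yl]-5-(l-menthyloxy)dihydrofuran-2(3H)-one
Product: 15 (3R,4R,5R)-3-[4-(benzyloxy)-3,5-dimethoxybenzyl]-4-(3,4-dimethoxybenzyl)-5-(l-menthyloxy)dihydrofuran-2(3H)-one
Conditions: NiCl2·6H2O, NaBH4, MeOH/THF, 0 °C
Reagents that add atoms: none
Why: Nickel boride desulfurisation (Ni2B made in situ) hydrogenolyses both benzylic C–S bonds and turns the dithiane carbon into the benzylic CH2 without touching a stereocentre; the aryl benzyl ether and the acyl acetal are expected to survive at 0 °C because NiCl2 consumes the borohydride rapidly.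

Step 9
Reactants: 15 (3R,4R,5R)-3-[4-(benzyloxy)-3,5-dimethoxybenzyl]-4-(3,4-dimethoxybenzyl)-5-(l-menthyloxy)dihydrofuran-2(3H)-one
Product: 18 (3R,4R)-3-[4-(benzyloxy)-3,5-dimethoxybenzyl]-4-(3,4-dimethoxybenzyl)dihydrofuran-2(3H)-one, via potassium aldehyde-carboxylate 16 (not isolated), via potassium hydroxy-carboxylate 17 (not isolated)
Conditions: KOH, NaBH4, EtOH/H2O, 0 °C → rt; then 2 M HCl to pH 1, rt
Reagents that add atoms: potassium hydroxide, [K+].[OH-] (potassium and one carboxylate oxygen of 16 and 17; after lactonisation at most that one oxygen stays in 18)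
Why: Hydrolysis–borohydride reduction–relactonisation of a γ-alkoxybutyrolactone: saponification of the acyl acetal releases menthol and aldehyde-carboxylate 16, borohydride present from the start reduces the aldehyde (former C5) before C4 can enolise, and acidification closes the γ-lactone on the untouched carboxyl carbon C2 by 5-exo-trig acyl substitution, so C3 and C4 are retained.

Step 10
Reactants: 18 (3R,4R)-3-[4-(benzyloxy)-3,5-dimethoxybenzyl]-4-(3,4-dimethoxybenzyl)dihydrofuran-2(3H)-one
Product: 19 (3R,4R)-4-(3,4-dimethoxybenzyl)-3-(4-hydroxy-3,5-dimethoxybenzyl)dihydrofuran-2(3H)-one (CNP0280366.1)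
Conditions: H2 (1 atm), 10% Pd/C, EtOAc/EtOH, rt
Reagents that add atoms: none
Why: Heterogeneous catalytic hydrogenolysis of the aryl benzyl ether; the two ArCH2–C bonds, the methyl ethers and the lactone are inert under these conditions.

## Compound list

1 | furfural (furan-2-carbaldehyde) | O=Cc1ccco1 | starting material
2 | 2,3,7-trioxabicyclo[2.2.1]hept-5-ene-1-carbaldehyde (furfural endoperoxide, racemic, not isolated) | O=CC12C=CC(OO1)O2 | intermediate
3 | 5-hydroxyfuran-2(5H)-one (racemic) | O=C1C=CC(O)O1 | intermediate
4 | (−)-menthol, (1R,2S,5R)-2-isopropyl-5-methylcyclohexan-1-ol | O[C@@H]1C[C@H](C)CC[C@H]1C(C)C | starting material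
5 | (5R)-5-{[(1R,2S,5R)-2-isopropyl-5-methylcyclohexyl]oxy}furan-2(5H)-one | O=C1C=C[C@H](O[C@@H]2C[C@H](C)CC[C@H]2C(C)C)O1 | intermediate
6 | veratraldehyde (3,4-dimethoxybenzaldehyde) | COc1ccc(C=O)cc1OC | starting material
7 | 2-(3,4-dimethoxyphenyl)-1,3-dithiane | COc1ccc(C2SCCCS2)cc1OC | intermediate
8 | syringaldehyde (4-hydroxy-3,5-dimethoxybenzaldehyde) | COc1cc(C=O)cc(OC)c1O | starting material
9 | 4-(benzyloxy)-3,5-dimethoxybenzaldehyde | COc1cc(C=O)cc(OC)c1OCc1ccccc1 | intermediate
10 | [4-(benzyloxy)-3,5-dimethoxyphenyl]methanol | COc1cc(CO)cc(OC)c1OCc1ccccc1 | intermediate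
11 | 4-(benzyloxy)-3,5-dimethoxybenzyl bromide | COc1cc(CBr)cc(OC)c1OCc1ccccc1 | intermediate
12 | 2-lithio-2-(3,4-dimethoxyphenyl)-1,3-dithiane (not isolated) | [Li]C1(SCCCS1)c1ccc(OC)c(OC)c1 | intermediate
13 | lithium (4R,5R)-4-[2-(3,4-dimethoxyphenyl)-1,3-dithian-2-yl]-5-(l-menthyloxy)-4,5-dihydrofuran-2-olate (not isolated) | [Li]OC1=C[C@@H](C2(SCCCS2)c2ccc(OC)c(OC)c2)[C@H](O[C@@H]2C[C@H](C)CC[C@H]2C(C)C)O1 | intermediate
14 | (3R,4R,5R)-3-[4-(benzyloxy)-3,5-dimethoxybenzyl]-4-[2-(3,4-dimethoxyphenyl)-1,3-dithian-2-yl]-5-(l-menthyloxy)dihydrofuran-2(3H)-one | O=C1O[C@@H](O[C@@H]2C[C@H](C)CC[C@H]2C(C)C)[C@H](C2(SCCCS2)c2ccc(OC)c(OC)c2)[C@H]1Cc1cc(OC)c(OCc2ccccc2)c(OC)c1 | intermediate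
15 | (3R,4R,5R)-3-[4-(benzyloxy)-3,5-dimethoxybenzyl]-4-(3,4-dimethoxybenzyl)-5-(l-menthyloxy)dihydrofuran-2(3H)-one | O=C1O[C@@H](O[C@@H]2C[C@H](C)CC[C@H]2C(C)C)[C@H](Cc2ccc(OC)c(OC)c2)[C@H]1Cc1cc(OC)c(OCc2ccccc2)c(OC)c1 | intermediate
16 | potassium (2R,3R)-2-[4-(benzyloxy)-3,5-dimethoxybenzyl]-3-(3,4-dimethoxybenzyl)-4-oxobutanoate (not isolated) | [K+].[O-]C(=O)[C@H](Cc1cc(OC)c(OCc2ccccc2)c(OC)c1)[C@@H](Cc1ccc(OC)c(OC)c1)C=O | intermediate
17 | potassium (2R,3R)-2-[4-(benzyloxy)-3,5-dimethoxybenzyl]-3-(3,4-dimethoxybenzyl)-4-hydroxybutanoate (not isolated) | [K+].[O-]C(=O)[C@H](Cc1cc(OC)c(OCc2ccccc2)c(OC)c1)[C@@H](Cc1ccc(OC)c(OC)c1)CO | intermediate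
18 | (3R,4R)-3-[4-(benzyloxy)-3,5-dimethoxybenzyl]-4-(3,4-dimethoxybenzyl)dihydrofuran-2(3H)-one | O=C1OC[C@H](Cc2ccc(OC)c(OC)c2)[C@H]1Cc1cc(OC)c(OCc2ccccc2)c(OC)c1 | intermediate
19 | (3R,4R)-4-(3,4-dimethoxybenzyl)-3-(4-hydroxy-3,5-dimethoxybenzyl)dihydrofuran-2(3H)-one | COc1ccc(C[C@H]2COC(=O)[C@@H]2Cc2cc(OC)c(O)c(OC)c2)cc1OC | target

## Step count and risks

Total step count: 10. Longest linear sequence: 7 steps (8 → 9 → 10 → 11 → 14 → 15 → 18 → 19, steps 4 to 10).

**Step 7 (key step).** What may go wrong: the alkylation stage. SN2 attack of the hindered, aggregated lithium enolate on the bromide may be slow enough for proton transfer from the product to the enolate, or O-alkylation, to compete. The fallback replaces alkylation by aldol trapping followed by deoxygenation. It sets out from 13, generated as in step 7. The enolate is quenched at −78 °C with aldehyde 9, which reacts with lactone enolates far faster than an alkyl halide. This should give the β-hydroxy lactone (3S,4R,5R)-3-{[4-(benzyloxy)-3,5-dimethoxyphenyl](hydroxy)methyl}-4-[2-(3,4-dimethoxyphenyl)-1,3-dithian-2-yl]-5-(l-menthyloxy)dihydrofuran-2(3H)-one F1. Both carbinol epimers are usable, and the descriptor at C3 changes only through the CIP ranking. Desulfurisation with Ni2B as in step 8 should give (3S,4R,5R)-3-{[4-(benzyloxy)-3,5-dimethoxyphenyl](hydroxy)methyl}-4-(3,4-dimethoxybenzyl)-5-(l-menthyloxy)dihydrofuran-2(3H)-one F2. Ionic hydrogenation of the electron-rich benzylic alcohol (Et3SiH, CF3CO2H, CH2Cl2, 0 °C) then removes the hydroxyl group, and the fallback comes back to the route at 15.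

**Step 9.** What may go wrong: enolisation of the open-chain aldehyde at C4 under hydroxide before hydride delivery, which would erode the trans relationship. The fallback unmasks the aldehyde under acid first. It sets out from 15. Hydrolysis of the menthyl acetal with 2 M HCl in dioxane at 60 °C should give the cyclic pseudo-acid (3R,4R)-3-[4-(benzyloxy)-3,5-dimethoxybenzyl]-4-(3,4-dimethoxybenzyl)-5-hydroxydihydrofuran-2(3H)-one F3 (C5 epimers), in which the aldehyde is stored as a lactol. Reduction with KBH4 in EtOH at 0 °C, with no hydroxide present, takes the small equilibrium amount of ring-opened form (16) through to 17, where the fallback comes back to the route. Acidification lactonises 17 to 18 as in step 9.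

**Step 8.** What may go wrong: attack of borohydride or methoxide on the acyl acetal carbonyl while Ni2B is being generated (ring opening and over-reduction before both C–S bonds are cleaved), or stalling after the first C–S cleavage. The fallback is a homolytic desulfurisation. It sets out from 14. Bu3SnH (excess) with AIBN in benzene at 80 °C cleaves the two benzylic C–S bonds by a radical chain, through the tertiary and then the secondary benzylic radical. The medium is neutral and aprotic with no nucleophile, so the benzyl ether and the acyl acetal should be untouched. The fallback comes back to the route at 15 directly; no new compound arises (entry F0).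

## Further compounds

F1 | step 7 | (3S,4R,5R)-3-{[4-(benzyloxy)-3,5-dimethoxyphenyl](hydroxy)methyl}-4-[2-(3,4-dimethoxyphenyl)-1,3-dithian-2-yl]-5-(l-menthyloxy)dihydrofuran-2(3H)-one (carbinol epimers) | O=C1O[C@@H](O[C@@H]2C[C@H](C)CC[C@H]2C(C)C)[C@H](C2(SCCCS2)c2ccc(OC)c(OC)c2)[C@H]1C(O)c1cc(OC)c(OCc2ccccc2)c(OC)c1
F2 | step 7 | (3S,4R,5R)-3-{[4-(benzyloxy)-3,5-dimethoxyphenyl](hydroxy)methyl}-4-(3,4-dimethoxybenzyl)-5-(l-menthyloxy)dihydrofuran-2(3H)-one (carbinol epimers) | O=C1O[C@@H](O[C@@H]2C[C@H](C)CC[C@H]2C(C)C)[C@H](Cc2ccc(OC)c(OC)c2)[C@H]1C(O)c1cc(OC)c(OCc2ccccc2)c(OC)c1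
F3 | step 9 | (3R,4R)-3-[4-(benzyloxy)-3,5-dimethoxybenzyl]-4-(3,4-dimethoxybenzyl)-5-hydroxydihydrofuran-2(3H)-one (C5 epimers) | O=C1OC(O)[C@H](Cc2ccc(OC)c(OC)c2)[C@H]1Cc1cc(OC)c(OCc2ccccc2)c(OC)c1
F0 | step 8 | none | none
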